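**Assumption:** labdane numbering and α/β descriptors are used for compounds 18–24; methyl diazoacetate (14) is taken as a commercial solution; the bisoxazoline antipode in step 8 is whichever one gives (1R,5R,6R)-17, to be confirmed on the first run.

## Retrosynthetic overview

1. Target 24 comes from diol 21 by Sharpless epoxidation, primary-alcohol oxidation and acetylation; 21 comes from β-keto ester 18 by α-face C4 methylation and two hydride reductions.
2. Key disconnection: rings A and B of 18 form together from bicyclo[3.1.0]hexanone 17. The five-membered ketone ring is expanded to ring A by opening the internal cyclopropane bond, while the allylsilane closes ring B and leaves the exocyclic methylene.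
3. 17 comes from diazo keto ester 16 by enantioselective intramolecular cyclopropanation, which sets the absolute configuration.
4. 16 is built right-to-left by two cycles of vinyl-metal addition and vinylation/Claisen rearrangement from aldehyde 4 (from 1 + 2), then a diazoacetate aldol/oxidation.
5. Ring order: cyclopropane and cyclopentanone (step 8), then rings A and B in one step (step 9), then the epoxide (step 12).

## Route

**Step 1**
Reactants: 1 2-(2-bromoethyl)-1,3-dioxolane; 2 methyl but-2-ynoate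
Product: 3 methyl (2E)-5-(1,3-dioxolan-2-yl)-3-methylpent-2-enoate
Conditions: Mg, THF, 25 °C; CuBr·SMe2 (1 equiv), THF, −78 °C; then 2, −78 °C; aq. NH4Cl
Reagents that add atoms: none
Why: syn conjugate addition (carbocupration) of the organocopper to the ynoate and protonation with retention at −78 °C give the (E)-trisubstituted enoate.

**Step 2**
Reactants: 3 methyl (2E)-5-(1,3-dioxolan-2-yl)-3-methylpent-2-enoate
Product: 4 methyl (2E)-3-methyl-6-oxohex-2-enoate
Conditions: 1 M HCl, THF, 25 °C
Reagents that add atoms: water O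
Why: acid hydrolysis of the dioxolane acetal; the enoate is stable to dilute acid.

**Step 3**
Reactants: 4 methyl (2E)-3-methyl-6-oxohex-2-enoate; 5 (2-bromoprop-2-en-1-yl)trimethylsilane
Product: 6 methyl (2E)-6-hydroxy-3-methyl-7-[(trimethylsilyl)methyl]octa-2,7-dienoate (racemic at C6)
Conditions: CrCl2 (4 equiv), NiCl2 (2 mol %), DMF, 25 °C
Reagents that add atoms: none
Why: Nozaki–Hiyama–Kishi coupling adds the alkenylchromium to the aldehyde and not to the ester; the new carbinol centre is racemic and is erased in step 4.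

**Step 4**
Reactants: 6 methyl (2E)-6-hydroxy-3-methyl-7-[(trimethylsilyl)methyl]octa-2,7-dienoate; 7 vinyl acetate
Product: 9 methyl (2E,6Z)-3-methyl-10-oxo-7-[(trimethylsilyl)methyl]deca-2,6-dienoate, via allyl vinyl ether 8 (not isolated)
Conditions: [IrCl(cod)]2 (1 mol %, cod = 1,5-cyclooctadiene), Na2CO3 (0.6 equiv), toluene, 100 °C; then 140 °C (sealed tube)
Reagents that add atoms: none
Why: iridium-catalysed transvinylation under acid-free conditions (tolerated by the allylsilane), then Claisen rearrangement through a chair with the side chain equatorial, which places the side chain trans to the new CH2CH2CHO arm (6Z allylsilane).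

**Step 5**
Reactants: 9 methyl (2E,6Z)-3-methyl-10-oxo-7-[(trimethylsilyl)methyl]deca-2,6-dienoate; 10 isopropenylmagnesium bromide
Product: 11 methyl (2E,6Z)-10-hydroxy-3,11-dimethyl-7-[(trimethylsilyl)methyl]dodeca-2,6,11-trienoate (racemic at C10)
Conditions: THF, −78 °C; aq. NH4Cl
Reagents that add atoms: none
Why: Grignard 1,2-addition to the aldehyde is much faster than attack on the conjugated ester at −78 °C; the carbinol centre is erased in step 6.

**Step 6**
Reactants: 11 methyl (2E,6Z)-10-hydroxy-3,11-dimethyl-7-[(trimethylsilyl)methyl]dodeca-2,6,11-trienoate; 7 vinyl acetate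
Product: 13 methyl (2E,6Z,10E)-3,11-dimethyl-14-oxo-7-[(trimethylsilyl)methyl]tetradeca-2,6,10-trienoate, via allyl vinyl ether 12 (not isolated)
Conditions: [IrCl(cod)]2 (1 mol %), Na2CO3 (0.6 equiv), toluene, 100 °C; then 140 °C (sealed tube)
Reagents that add atoms: none
Why: second transvinylation/Claisen rearrangement; the chair transition state gives the (10E) methyl-substituted alkene as in Johnson-type isoprenoid chain extension.

**Step 7**
Reactants: 13 methyl (2E,6Z,10E)-3,11-dimethyl-14-oxo-7-[(trimethylsilyl)methyl]tetradeca-2,6,10-trienoate; 14 methyl diazoacetate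
Product: 16 dimethyl (6E,10Z,14E)-2-diazo-6,14-dimethyl-3-oxo-10-[(trimethylsilyl)methyl]hexadeca-6,10,14-trienedioate, via β-hydroxy diazo ester 15 (not isolated)
Conditions: DBU (20 mol %), DMSO, 25 °C; then IBX (2 equiv), 25 °C
Reagents that add atoms: none
Why: DBU-catalysed aldol addition of the diazoacetate to the aldehyde, then IBX oxidation of the β-hydroxy-α-diazo ester in the same pot, gives the α-diazo-β-keto ester.

**Step 8**
Reactants: 16 dimethyl (6E,10Z,14E)-2-diazo-6,14-dimethyl-3-oxo-10-[(trimethylsilyl)methyl]hexadeca-6,10,14-trienedioate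
Product: 17 methyl (1R,5R,6R)-6-[(3Z,7E)-9-methoxy-7-methyl-9-oxo-3-[(trimethylsilyl)methyl]nona-3,7-dien-1-yl]-5-methyl-2-oxobicyclo[3.1.0]hexane-1-carboxylate
Conditions: CuOTf·0.5C6H6 (5 mol %), 2,2'-isopropylidenebis(4-tert-butyl-2-oxazoline) (6 mol %), toluene, 50 °C, slow addition
Reagents that add atoms: none
Why: enantioselective intramolecular cyclopropanation of the α-diazo-β-keto ester by a copper–bisoxazoline carbene; stereospecific syn addition to the proximal (E)-alkene puts the chain cis to the bridgehead methyl, and the ligand fixes the absolute configuration of all three centres.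

**Step 9**
Reactants: 17 methyl (1R,5R,6R)-6-[(3Z,7E)-9-methoxy-7-methyl-9-oxo-3-[(trimethylsilyl)methyl]nona-3,7-dien-1-yl]-5-methyl-2-oxobicyclo[3.1.0]hexane-1-carboxylate
Product: 18 dimethyl (13E)-3-oxo-4-demethyl-labda-8(17),13-diene-15,19-dioate (C4 carries H and CO2Me; keto/enol and C4-epimer mixture, drawn with equatorial CO2Me; 5α-H, 9α-H, 10β-CH3)
Conditions: MeAlCl2 (1.5 equiv), CH2Cl2, −78 → −40 °C; aq. NaHCO3
Reagents that add atoms: none
Why: Proposed new method: ring-expanding bicyclisation. MeAlCl2 chelates the keto ester and polarises the internal cyclopropane bond between the ester-bearing carbon and the tertiary methyl-bearing bridgehead; the allylsilane CH carbon attacks that bridgehead with inversion through a chair (the only ring size available is six), so the cyclopentanone becomes the cyclohexanone ring A, ring B closes trans-fused with the side chain equatorial, and the β-silyl cation loses Me3Si to give the 8(17)-alkene; the closest known reaction types are the acid-promoted acylcyclopropane–olefin cyclisation, SN2-like opening of acceptor-activated cyclopropanes by π-nucleophiles and allylsilane-terminated cation–olefin cyclisation, none shown for the internal bond of a fused bicyclo[3.1.0]hexanone keto ester with formation of two rings.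

**Step 10**
Reactants: 18 dimethyl (13E)-3-oxo-4-demethyl-labda-8(17),13-diene-15,19-dioate
Product: 19 dimethyl (13E)-3-oxolabda-8(17),13-diene-15,19-dioate (4α-CH3, 4β-CO2Me)
Conditions: MeI (3 equiv), K2CO3, acetone, 25 °C
Reagents that add atoms: iodomethane CI
Why: C-alkylation of the β-keto ester enolate from the α-face, away from the axial C10 methyl, puts the new methyl equatorial and leaves the ester axial (C19).

**Step 11**
Reactants: 19 dimethyl (13E)-3-oxolabda-8(17),13-diene-15,19-dioate
Product: 21 methyl (13E)-3α,15-dihydroxylabda-8(17),13-dien-19-oate, via hydroxy enoate 20 (not isolated)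
Conditions: LiBH(s-Bu)3 (1.2 equiv), THF, −78 °C; then i-Bu2AlH (2.5 equiv), −78 → −40 °C; aq. KNaC4H4O6
Reagents that add atoms: none
Why: the bulky borohydride attacks the C3 ketone equatorially to give the axial 3α-alcohol, then i-Bu2AlH reduces the unhindered enoate 1,2 to the allylic alcohol while the axial neopentyl C19 ester is too hindered to react at low temperature.

**Step 12**
Reactants: 21 methyl (13E)-3α,15-dihydroxylabda-8(17),13-dien-19-oate
Product: 22 methyl (13R,14R)-13,14-epoxy-3α,15-dihydroxylabd-8(17)-en-19-oate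
Conditions: Ti(OiPr)4 (20 mol %), D-(−)-diethyl tartrate (24 mol %), t-BuOOH, 4 Å molecular sieves, CH2Cl2, −20 °C
Reagents that add atoms: tert-butyl hydroperoxide CC(C)(C)OO
Why: Sharpless asymmetric epoxidation acts only on the allylic alcohol; D-(−)-tartrate gives the (13R,14R) epoxy alcohol by analogy with geraniol, under reagent control.

**Step 13**
Reactants: 22 methyl (13R,14R)-13,14-epoxy-3α,15-dihydroxylabd-8(17)-en-19-oate
Product: 23 methyl (13R,14S)-13,14-epoxy-3α-hydroxy-15-oxolabd-8(17)-en-19-oate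
Conditions: TEMPO (10 mol %), PhI(OAc)2 (1.2 equiv), CH2Cl2, 25 °C
Reagents that add atoms: none
Why: oxoammonium (TEMPO) oxidation takes the primary alcohol to the aldehyde and leaves the hindered axial secondary alcohol and the epoxide untouched; the C14 descriptor changes only through priorities.

**Step 14**
Reactants: 23 methyl (13R,14S)-13,14-epoxy-3α-hydroxy-15-oxolabd-8(17)-en-19-oate
Product: 24 methyl (13R,14S)-3α-acetoxy-13,14-epoxy-15-oxolabd-8(17)-en-19-oate (target, CNP0145900.1)
Conditions: Ac2O (3 equiv), DMAP (0.2 equiv), pyridine, CH2Cl2, 25 °C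
Reagents that add atoms: acetic anhydride CC(=O)OC(C)=O
Why: DMAP-catalysed acetylation of the 3α-alcohol with retention at C3; no stereocentre is touched.

## Compound list

1 | 2-(2-bromoethyl)-1,3-dioxolane | BrCCC1OCCO1 | starting material
2 | methyl but-2-ynoate | CC#CC(=O)OC | starting material
3 | methyl (2E)-5-(1,3-dioxolan-2-yl)-3-methylpent-2-enoate | COC(=O)/C=C(\C)CCC1OCCO1 | intermediate
4 | methyl (2E)-3-methyl-6-oxohex-2-enoate | COC(=O)/C=C(\C)CCC=O | intermediate
5 | (2-bromoprop-2-en-1-yl)trimethylsilane | C=C(Br)C[Si](C)(C)C | starting material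
6 | methyl (2E)-6-hydroxy-3-methyl-7-[(trimethylsilyl)methyl]octa-2,7-dienoate (racemic) | COC(=O)/C=C(\C)CCC(O)C(=C)C[Si](C)(C)C | intermediate
7 | vinyl acetate | C=COC(C)=O | starting material
8 | methyl (2E)-6-(ethenyloxy)-3-methyl-7-[(trimethylsilyl)methyl]octa-2,7-dienoate (racemic) | COC(=O)/C=C(\C)CCC(OC=C)C(=C)C[Si](C)(C)C | intermediate
9 | methyl (2E,6Z)-3-methyl-10-oxo-7-[(trimethylsilyl)methyl]deca-2,6-dienoate | COC(=O)/C=C(\C)CC/C=C(\C[Si](C)(C)C)CCC=O | intermediate
10 | isopropenylmagnesium bromide | CC(=C)[Mg]Br | starting material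
11 | methyl (2E,6Z)-10-hydroxy-3,11-dimethyl-7-[(trimethylsilyl)methyl]dodeca-2,6,11-trienoate (racemic) | COC(=O)/C=C(\C)CC/C=C(\C[Si](C)(C)C)CCC(O)C(C)=C | intermediate
12 | methyl (2E,6Z)-10-(ethenyloxy)-3,11-dimethyl-7-[(trimethylsilyl)methyl]dodeca-2,6,11-trienoate (racemic) | COC(=O)/C=C(\C)CC/C=C(\C[Si](C)(C)C)CCC(OC=C)C(C)=C | intermediate
13 | methyl (2E,6Z,10E)-3,11-dimethyl-14-oxo-7-[(trimethylsilyl)methyl]tetradeca-2,6,10-trienoate | COC(=O)/C=C(\C)CC/C=C(\C[Si](C)(C)C)CC/C=C(\C)CCC=O | intermediate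
14 | methyl diazoacetate | COC(=O)C=[N+]=[N-] | starting material
15 | dimethyl (6E,10Z,14E)-2-diazo-3-hydroxy-6,14-dimethyl-10-[(trimethylsilyl)methyl]hexadeca-6,10,14-trienedioate (racemic) | COC(=O)/C=C(\C)CC/C=C(\C[Si](C)(C)C)CC/C=C(\C)CCC(O)C(=[N+]=[N-])C(=O)OC | intermediate
16 | dimethyl (6E,10Z,14E)-2-diazo-6,14-dimethyl-3-oxo-10-[(trimethylsilyl)methyl]hexadeca-6,10,14-trienedioate | COC(=O)/C=C(\C)CC/C=C(\C[Si](C)(C)C)CC/C=C(\C)CCC(=O)C(=[N+]=[N-])C(=O)OC | intermediate
17 | methyl (1R,5R,6R)-6-[(3Z,7E)-9-methoxy-7-methyl-9-oxo-3-[(trimethylsilyl)methyl]nona-3,7-dien-1-yl]-5-methyl-2-oxobicyclo[3.1.0]hexane-1-carboxylate | COC(=O)[C@]12[C@H](CC/C(C[Si](C)(C)C)=C/CC/C(C)=C/C(=O)OC)[C@@]1(C)CCC2=O | intermediate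
18 | dimethyl (13E)-3-oxo-4-demethyl-labda-8(17),13-diene-15,19-dioate (C4-H, epimerisable; drawn with equatorial ester) | C=C1CC[C@@H]2[C@](C)(CCC(=O)[C@H]2C(=O)OC)[C@H]1CC/C(C)=C/C(=O)OC | intermediate
19 | dimethyl (13E)-3-oxolabda-8(17),13-diene-15,19-dioate | C=C1CC[C@@H]2[C@](C)(CCC(=O)[C@]2(C)C(=O)OC)[C@H]1CC/C(C)=C/C(=O)OC | intermediate
20 | dimethyl (13E)-3α-hydroxylabda-8(17),13-diene-15,19-dioate | C=C1CC[C@@H]2[C@](C)(CC[C@@H](O)[C@]2(C)C(=O)OC)[C@H]1CC/C(C)=C/C(=O)OC | intermediate
21 | methyl (13E)-3α,15-dihydroxylabda-8(17),13-dien-19-oate | C=C1CC[C@@H]2[C@](C)(CC[C@@H](O)[C@]2(C)C(=O)OC)[C@H]1CC/C(C)=C/CO | intermediate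
22 | methyl (13R,14R)-13,14-epoxy-3α,15-dihydroxylabd-8(17)-en-19-oate | C=C1CC[C@@H]2[C@](C)(CC[C@@H](O)[C@]2(C)C(=O)OC)[C@H]1CC[C@@]1(C)O[C@@H]1CO | intermediate
23 | methyl (13R,14S)-13,14-epoxy-3α-hydroxy-15-oxolabd-8(17)-en-19-oate | C=C1CC[C@@H]2[C@](C)(CC[C@@H](O)[C@]2(C)C(=O)OC)[C@H]1CC[C@@]1(C)O[C@@H]1C=O | intermediate
24 | methyl (13R,14S)-3α-acetoxy-13,14-epoxy-15-oxolabd-8(17)-en-19-oate | C=C1CC[C@@H]2[C@](C)(CC[C@@H](OC(C)=O)[C@]2(C)C(=O)OC)[C@H]1CC[C@@]1(C)O[C@@H]1C=O | target

## Step count and risks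

Total steps: 14. Longest linear sequence: 14 (from 1 and 2 to 24).

**Step 8 (enantioselectivity and yield of the carbene cyclopropanation on an α-diazo-β-keto methyl ester).** The fallback sets out from aldehyde 13 and comes back at keto ester 18, avoiding both carbene and cyclopropane. Aldehyde 13 is homologated with 14 and catalytic SnCl2 (Roskamp reaction) to dimethyl (6E,10Z,14E)-6,14-dimethyl-3-oxo-10-[(trimethylsilyl)methyl]hexadeca-6,10,14-trienedioate F1. This is brominated with NBS and catalytic Mg(ClO4)2 to the α-bromo β-keto ester F2. A bromine-atom-transfer radical bicyclisation under chiral Lewis acid control (Mg(ClO4)2 with a bisoxazoline, Et3B/O2, toluene, −78 °C), a known enantioselective route to trans-decalin β-keto esters, then gives the tertiary β-silyl bromide F3. Bu4NF removes Me3Si and Br from F3 to form the exocyclic alkene of 18.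

**Step 9 (the proposed ring-expanding bicyclisation).** The main dangers are opening without olefin capture, protodesilylation and loss of stereospecificity at the bridgehead. The fallback uses known reaction types in two stages, sets out from 17 and comes back at 18. MgBr2·OEt2 in CH2Cl2 opens the activated cyclopropane at the tertiary carbon (homoconjugate addition of bromide) to the ring-expanded methyl 5-bromo-5-methyl-2-oxo-6-[(3Z,7E)-9-methoxy-7-methyl-9-oxo-3-[(trimethylsilyl)methyl]nona-3,7-dien-1-yl]cyclohexane-1-carboxylate F4. Ionising F4 with AgOTf and 2,6-di-tert-butylpyridine at −78 °C triggers a conventional allylsilane-terminated cation–olefin cyclisation to 18, with the C5 centre set in step 8 directing the trans ring fusion.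

**Step 14 (acetylation of the hindered axial 3α-alcohol beside a base-sensitive epoxy aldehyde).** The fallback moves the acetylation ahead of the epoxide, sets out from diol 21 and comes back at target 24. Diol 21 is bis-acetylated (Ac2O, DMAP) to methyl (13E)-3α,15-diacetoxylabda-8(17),13-dien-19-oate F5. The primary allylic acetate alone is cleaved (K2CO3, MeOH, 0 °C) to methyl (13E)-3α-acetoxy-15-hydroxylabda-8(17),13-dien-19-oate F6. Sharpless epoxidation with D-(−)-diethyl tartrate gives methyl (13R,14R)-3α-acetoxy-13,14-epoxy-15-hydroxylabd-8(17)-en-19-oate F7, and Dess–Martin periodinane oxidation of F7 gives 24.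

## Further compounds

F1 | step 8 | dimethyl (6E,10Z,14E)-6,14-dimethyl-3-oxo-10-[(trimethylsilyl)methyl]hexadeca-6,10,14-trienedioate | COC(=O)/C=C(\C)CC/C=C(\C[Si](C)(C)C)CC/C=C(\C)CCC(=O)CC(=O)OC
F2 | step 8 | dimethyl (6E,10Z,14E)-2-bromo-6,14-dimethyl-3-oxo-10-[(trimethylsilyl)methyl]hexadeca-6,10,14-trienedioate | COC(=O)/C=C(\C)CC/C=C(\C[Si](C)(C)C)CC/C=C(\C)CCC(=O)C(Br)C(=O)OC
F3 | step 8 | dimethyl (13E)-8-bromo-3-oxo-17-(trimethylsilyl)-4-demethyl-labd-13-ene-15,19-dioate (C8 configuration not defined) | C[Si](C)(C)CC1(Br)CC[C@@H]2[C@](C)(CCC(=O)[C@H]2C(=O)OC)[C@H]1CC/C(C)=C/C(=O)OC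
F4 | step 9 | methyl 5-bromo-5-methyl-2-oxo-6-[(3Z,7E)-9-methoxy-7-methyl-9-oxo-3-[(trimethylsilyl)methyl]nona-3,7-dien-1-yl]cyclohexane-1-carboxylate (C6 as in 17) | COC(=O)C1C(=O)CCC(C)(Br)[C@H]1CC/C(C[Si](C)(C)C)=C/CC/C(C)=C/C(=O)OC
F5 | step 14 | methyl (13E)-3α,15-diacetoxylabda-8(17),13-dien-19-oate | C=C1CC[C@@H]2[C@](C)(CC[C@@H](OC(C)=O)[C@]2(C)C(=O)OC)[C@H]1CC/C(C)=C/COC(C)=O
F6 | step 14 | methyl (13E)-3α-acetoxy-15-hydroxylabda-8(17),13-dien-19-oate | C=C1CC[C@@H]2[C@](C)(CC[C@@H](OC(C)=O)[C@]2(C)C(=O)OC)[C@H]1CC/C(C)=C/CO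
F7 | step 14 | methyl (13R,14R)-3α-acetoxy-13,14-epoxy-15-hydroxylabd-8(17)-en-19-oate | C=C1CC[C@@H]2[C@](C)(CC[C@@H](OC(C)=O)[C@]2(C)C(=O)OC)[C@H]1CC[C@@]1(C)O[C@@H]1CO
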